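**Plan**

- Retrosynthesis: the ten benzyl ethers come off first. The upper C3–OH and C4–H are then taken back to a C3=C4 alkene (a 4-arylflav-3-ene). Ring C of the upper unit is cut at C4–C4a and O1–C2 in one operation, and the remaining enone is cut at C2–C3 (aldol) and at C4–C8 of ring D (acylation of an aryllithium).
- Enabling feature (flavan numbering; upper unit rings A, C, B with B the trihydroxyphenyl ring; lower unit rings D, F, E): C4 carries ring A through C4a and ring D through its C8, and C2 carries ring B and O1. C2–C3–C4 is therefore a 1,1,3-triarylallyl unit that ring A clamps through C4a and O1, which is what a palladium vinylcarbene/allyl sequence assembles.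
- Forward: rings D, F, E come intact from (−)-epicatechin. C8 of ring D is brominated, lithiated and acetylated (C4 and C3), the acetyl group is condensed with the ring B aldehyde (C2–C3), and the enone is converted into its N-tosylhydrazone. Ring C is closed last onto the ring A iodophenol made from phloroglucinol.
- Stereochemistry: C2 and C3 of the lower unit are those of (−)-epicatechin. Upper C2 is set by the chiral ligand in the allylic etherification. Upper C3 and C4 follow from syn hydroboration on the face opposite ring B, which gives the 2,3-trans-3,4-trans array.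

Key step: step 10

Remark: hydrazone 14 is used as the mixture of C=N isomers, since both give the same diazo compound 18; the ligand enantiomer of step 10 is chosen to be the one that leads to 2S, and a pilot run checks the sense.

**Route**

Step 1
Reactants: 1 (−)-epicatechin
Product: 2 5,7,3',4'-tetra-O-benzyl-(−)-epicatechin
Conditions: BnBr (4.4 equiv), K2CO3, DMF, 0 °C → rt
Reagents that add atoms: benzyl bromide (BrCc1ccccc1)
Why: Williamson etherification: K2CO3 ionises only the four phenols, so the secondary 3-OH stays free, and the mild base avoids ring opening at C2, so both stereocentres are untouched.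

Step 2
Reactants: 2 5,7,3',4'-tetra-O-benzyl-(−)-epicatechin
Product: 3 8-bromo-5,7,3',4'-tetra-O-benzyl-(−)-epicatechin
Conditions: NBS (1.0 equiv), CH2Cl2, −78 °C → rt
Reagents that add atoms: N-bromosuccinimide (O=C1CCC(=O)N1Br)
Why: Electrophilic aromatic bromination: the phloroglucinol-type ring is by far the most electron-rich ring, and in 5,7-di-O-benzyl flavan-3-ol ethers NBS is known to attack C8 in preference to C6.

Step 3
Reactants: 3 8-bromo-5,7,3',4'-tetra-O-benzyl-(−)-epicatechin
Product: 4 8-bromo-3,5,7,3',4'-penta-O-benzyl-(−)-epicatechin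
Conditions: NaH, BnBr, DMF, 0 °C → rt
Reagents that add atoms: benzyl bromide (BrCc1ccccc1)
Why: Williamson etherification of the secondary alkoxide; with no free phenol left there is no quinone methide pathway to epimerise C2, and the aryl bromide is inert to NaH.

Step 4
Reactants: 4 8-bromo-3,5,7,3',4'-penta-O-benzyl-(−)-epicatechin; 5 N-methoxy-N-methylacetamide
Product: 8 8-acetyl-3,5,7,3',4'-penta-O-benzyl-(−)-epicatechin, via C8 aryllithium 6 (not isolated), via lithium hemiaminal alkoxide 7 (not isolated)
Conditions: t-BuLi (2.1 equiv), THF, −78 °C; then 5, −78 → 0 °C; 1 M HCl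
Reagents that add atoms: none
Why: Bromine–lithium exchange (fast at −78 °C, the second equivalent of t-BuLi destroying t-BuBr) followed by Weinreb ketone synthesis, in which the chelated tetrahedral adduct 7 prevents a second addition and releases the methyl ketone only on acidic work-up.

Step 5
Reactants: 9 3,4,5-trihydroxybenzaldehyde
Product: 10 3,4,5-tris(benzyloxy)benzaldehyde
Conditions: BnBr (3.3 equiv), K2CO3, DMF, 60 °C
Reagents that add atoms: benzyl bromide (BrCc1ccccc1)
Why: Williamson etherification of the three phenols; the aldehyde is inert to K2CO3 and benzyl bromide.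

Step 6
Reactants: 8 8-acetyl-3,5,7,3',4'-penta-O-benzyl-(−)-epicatechin; 10 3,4,5-tris(benzyloxy)benzaldehyde
Product: 12 (E)-1-(penta-O-benzylepicatechin-8-yl)-3-[3,4,5-tris(benzyloxy)phenyl]prop-2-en-1-one, via aldol adduct 11 (not isolated)
Conditions: KOH, EtOH/THF, rt → 40 °C
Reagents that add atoms: none
Why: Claisen–Schmidt condensation: only ketone 8 can form an enolate and aldehyde 10 has no α-hydrogen, and E1cB dehydration of aldol 11 gives the conjugated E enone, as is routine for 2',6'-dialkoxyacetophenones.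

Step 7
Reactants: 12 (E)-enone; 13 p-toluenesulfonyl hydrazide
Product: 14 N-tosylhydrazone of enone 12
Conditions: 13 (1.2 equiv), HCl (cat.), MeOH/THF, 50 °C
Reagents that add atoms: none
Why: Acid-catalysed condensation of the ketone with the sulfonyl hydrazide (hydrazone formation); under acidic conditions at moderate temperature 1,2-addition to the protonated carbonyl group is favoured over aza-Michael addition, and both C=N isomers are usable because they give the same diazo compound.

Step 8
Reactants: 15 phloroglucinol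
Product: 16 3,5-bis(benzyloxy)phenol
Conditions: BnBr (2.0 equiv), K2CO3, DMF, 0 °C → rt
Reagents that add atoms: benzyl bromide (BrCc1ccccc1)
Why: Williamson etherification with two equivalents of benzyl bromide; the alkylation is statistical, so the diether is separated by chromatography from the mono- and triethers, a known if unselective preparation of this phenol.

Step 9
Reactants: 16 3,5-bis(benzyloxy)phenol
Product: 17 2-iodo-3,5-bis(benzyloxy)phenol
Conditions: NIS (1.0 equiv), CH2Cl2, −40 → 0 °C
Reagents that add atoms: N-iodosuccinimide (O=C1CCC(=O)N1I)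
Why: Electrophilic aromatic iodination: C2 and C6 are equivalent, ortho to the free hydroxyl and less crowded than C4 between the two benzyloxy groups, so the 2-iodo isomer should predominate and the 4-iodo isomer is removed by chromatography.

Step 10
Reactants: 17 2-iodo-3,5-bis(benzyloxy)phenol; 14 N-tosylhydrazone of enone 12
Product: 19 (2S)-deca-O-benzyl-4-arylflav-3-ene dimer, via vinyl diazo compound 18 (not isolated)
Conditions: Pd2(dba)3 (5 mol%), the appropriate enantiomer of the TADDOL-derived N,N-dimethylphosphoramidite (20 mol%), LiOt-Bu (3.5 equiv), 17 (1.3 equiv), 1,4-dioxane, 80 °C, 14 added slowly by syringe pump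
Reagents that add atoms: none
Why: Oxidative addition of zerovalent palladium to the C–I bond of the lithium phenoxide of 17 gives an arylpalladium iodide; LiOt-Bu converts 14 by Bamford–Stevens elimination of sulfinate into vinyl diazo compound 18, which loses N2 at palladium to give a vinylcarbene complex with the carbene carbon at C4, and 1,1-migratory insertion of ring A then makes C4–C4a and generates an η3-allyl complex across C4, C3 and C2 that has no sp3 β-hydrogen for elimination. The ortho phenoxide adds to C2 on the face remote from palladium, which makes O1–C2, closes ring C in a 6-endo allylic etherification and releases zerovalent palladium. The closest known reaction type is the palladium-catalysed coupling of aryl halides with α,β-unsaturated N-tosylhydrazones in which the allyl complex is trapped by an N or O nucleophile, combined with the phosphoramidite-controlled 6-endo allylic etherification used for 2-aryl-2H-chromenes. C2 is the only new stereocentre and is controlled by the chiral phosphoramidite: the diastereomeric allyl complexes equilibrate by η3–η1–η3 slippage and the ligand selects the one whose ring closure gives 2S, the centres of the lower unit being too far away to decide the outcome. Two selectivities are needed: attack at C2 and not C4, secured because closure at the diaryl-bearing C4 would form a four-membered oxete, and carbene transfer faster than 1,5-cyclisation of 18 to a pyrazole, secured by adding 14 slowly to an excess of the arylpalladium species.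

Step 11
Reactants: 19 (2S)-deca-O-benzyl-4-arylflav-3-ene dimer
Product: 21 deca-O-benzyl gallocatechin-(4α→8)-epicatechin bearing a free upper 3-OH (2R,3S,4S; lower unit 2R,3R), via C3 alkylborane 20 (not isolated)
Conditions: BH3·SMe2, THF, 0 °C → rt; then NaOH (aq), H2O2, 0 °C → rt
Reagents that add atoms: hydrogen peroxide (OO)
Why: Brown hydroboration–oxidation: boron adds to the less substituted C3 and hydrogen to the diaryl-bearing C4 in a syn fashion from the face opposite the C2 aryl group (ring B), and oxidation with retention gives 3-OH trans to ring B and ring D trans to 3-OH, that is 2R,3S,4S.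

Step 12
Reactants: 21 deca-O-benzyl dimer with free upper 3-OH
Product: 22 gallocatechin-(4α→8)-epicatechin (CNP0225927.3)
Conditions: H2 (1 atm), Pd(OH)2/C, THF/MeOH/H2O, rt
Reagents that add atoms: none
Why: Catalytic hydrogenolysis of the ten benzyl ethers over Pd(OH)2/C at 1 atm, conditions under which the C2–O1 and C4–C8 benzylic bonds of benzylated proanthocyanidins are known to survive, so no stereocentre is touched.

**Compound list**

1 | (−)-epicatechin, (2R,3R)-2-(3,4-dihydroxyphenyl)chromane-3,5,7-triol | Oc1cc(O)c2c(c1)O[C@H](c1ccc(O)c(O)c1)[C@H](O)C2 | starting material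
2 | 5,7,3',4'-tetra-O-benzyl-(−)-epicatechin (2R,3R; free 3-OH) | O(Cc9ccccc9)c1cc(OCc9ccccc9)c2c(c1)O[C@H](c1ccc(OCc9ccccc9)c(OCc9ccccc9)c1)[C@H](O)C2 | intermediate
3 | 8-bromo-5,7,3',4'-tetra-O-benzyl-(−)-epicatechin (2R,3R) | O(Cc9ccccc9)c1cc(OCc9ccccc9)c2c(c1Br)O[C@H](c1ccc(OCc9ccccc9)c(OCc9ccccc9)c1)[C@H](O)C2 | intermediate
4 | 8-bromo-3,5,7,3',4'-penta-O-benzyl-(−)-epicatechin (2R,3R) | O(Cc9ccccc9)c1cc(OCc9ccccc9)c2c(c1Br)O[C@H](c1ccc(OCc9ccccc9)c(OCc9ccccc9)c1)[C@H](OCc9ccccc9)C2 | intermediate
5 | N-methoxy-N-methylacetamide | CC(=O)N(C)OC | starting material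
6 | 8-lithio-3,5,7,3',4'-penta-O-benzylepicatechin (2R,3R) | O(Cc9ccccc9)c1cc(OCc9ccccc9)c2c(c1[Li])O[C@H](c1ccc(OCc9ccccc9)c(OCc9ccccc9)c1)[C@H](OCc9ccccc9)C2 | intermediate
7 | lithium alkoxide of the C8 hemiaminal ArC(CH3)(OLi)N(OCH3)CH3 (flavan 2R,3R; hemiaminal carbon unassigned) | O(Cc9ccccc9)c1cc(OCc9ccccc9)c2c(c1C(C)(O[Li])N(C)OC)O[C@H](c1ccc(OCc9ccccc9)c(OCc9ccccc9)c1)[C@H](OCc9ccccc9)C2 | intermediate
8 | 8-acetyl-3,5,7,3',4'-penta-O-benzyl-(−)-epicatechin (2R,3R) | O(Cc9ccccc9)c1cc(OCc9ccccc9)c2c(c1C(C)=O)O[C@H](c1ccc(OCc9ccccc9)c(OCc9ccccc9)c1)[C@H](OCc9ccccc9)C2 | intermediate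
9 | 3,4,5-trihydroxybenzaldehyde | O=Cc1cc(O)c(O)c(O)c1 | starting material
10 | 3,4,5-tris(benzyloxy)benzaldehyde | O=Cc1cc(OCc9ccccc9)c(OCc9ccccc9)c(OCc9ccccc9)c1 | intermediate
11 | aldol adduct, 3-hydroxy-1-(penta-O-benzylepicatechin-8-yl)-3-[3,4,5-tris(benzyloxy)phenyl]propan-1-one (flavan 2R,3R; carbinol centre unassigned) | O(Cc9ccccc9)c1cc(OCc9ccccc9)c2c(c1C(=O)CC(O)c1cc(OCc9ccccc9)c(OCc9ccccc9)c(OCc9ccccc9)c1)O[C@H](c1ccc(OCc9ccccc9)c(OCc9ccccc9)c1)[C@H](OCc9ccccc9)C2 | intermediate
12 | (E)-1-[(2R,3R)-3,5,7,3',4'-penta-O-benzylepicatechin-8-yl]-3-[3,4,5-tris(benzyloxy)phenyl]prop-2-en-1-one | O(Cc9ccccc9)c1cc(OCc9ccccc9)c2c(c1C(=O)/C=C/c1cc(OCc9ccccc9)c(OCc9ccccc9)c(OCc9ccccc9)c1)O[C@H](c1ccc(OCc9ccccc9)c(OCc9ccccc9)c1)[C@H](OCc9ccccc9)C2 | intermediate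
13 | p-toluenesulfonyl hydrazide | Cc1ccc(cc1)S(=O)(=O)NN | starting material
14 | N-tosylhydrazone of enone 12 (E alkene; C=N isomer mixture; flavan 2R,3R) | O(Cc9ccccc9)c1cc(OCc9ccccc9)c2c(c1C(=NNS(=O)(=O)c1ccc(C)cc1)/C=C/c1cc(OCc9ccccc9)c(OCc9ccccc9)c(OCc9ccccc9)c1)O[C@H](c1ccc(OCc9ccccc9)c(OCc9ccccc9)c1)[C@H](OCc9ccccc9)C2 | intermediate
15 | phloroglucinol | Oc1cc(O)cc(O)c1 | starting material
16 | 3,5-bis(benzyloxy)phenol | Oc1cc(OCc9ccccc9)cc(OCc9ccccc9)c1 | intermediate
17 | 2-iodo-3,5-bis(benzyloxy)phenol | Oc1cc(OCc9ccccc9)cc(OCc9ccccc9)c1I | intermediate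
18 | vinyl diazo compound, (E)-1-diazo-1-(penta-O-benzylepicatechin-8-yl)-3-[3,4,5-tris(benzyloxy)phenyl]prop-2-ene (flavan 2R,3R) | O(Cc9ccccc9)c1cc(OCc9ccccc9)c2c(c1C(=[N+]=[N-])/C=C/c1cc(OCc9ccccc9)c(OCc9ccccc9)c(OCc9ccccc9)c1)O[C@H](c1ccc(OCc9ccccc9)c(OCc9ccccc9)c1)[C@H](OCc9ccccc9)C2 | intermediate
19 | (2S)-5,7-bis(benzyloxy)-2-[3,4,5-tris(benzyloxy)phenyl]-4-[(2R,3R)-3,5,7,3',4'-penta-O-benzylepicatechin-8-yl]-2H-chromene (4-arylflav-3-ene) | O(Cc9ccccc9)c1cc(OCc9ccccc9)c2c(c1)O[C@H](c1cc(OCc9ccccc9)c(OCc9ccccc9)c(OCc9ccccc9)c1)C=C2c1c(OCc9ccccc9)cc(OCc9ccccc9)c3c1O[C@H](c1ccc(OCc9ccccc9)c(OCc9ccccc9)c1)[C@H](OCc9ccccc9)C3 | intermediate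
20 | (2S,3S,4S)-3-boryl (BH2) flavan from syn addition of H–B to 19, boron at C3 trans to ring B, ring D at C4 cis to ring B (lower unit 2R,3R) | O(Cc9ccccc9)c1cc(OCc9ccccc9)c2c(c1)O[C@H](c1cc(OCc9ccccc9)c(OCc9ccccc9)c(OCc9ccccc9)c1)[C@@H](B)[C@@H]2c1c(OCc9ccccc9)cc(OCc9ccccc9)c3c1O[C@H](c1ccc(OCc9ccccc9)c(OCc9ccccc9)c1)[C@H](OCc9ccccc9)C3 | intermediate
21 | (2R,3S,4S)-5,7-bis(benzyloxy)-2-[3,4,5-tris(benzyloxy)phenyl]-4-[(2R,3R)-3,5,7,3',4'-penta-O-benzylepicatechin-8-yl]chroman-3-ol (deca-O-benzyl dimer, free upper 3-OH) | O(Cc9ccccc9)c1cc(OCc9ccccc9)c2c(c1)O[C@H](c1cc(OCc9ccccc9)c(OCc9ccccc9)c(OCc9ccccc9)c1)[C@@H](O)[C@@H]2c1c(OCc9ccccc9)cc(OCc9ccccc9)c3c1O[C@H](c1ccc(OCc9ccccc9)c(OCc9ccccc9)c1)[C@H](OCc9ccccc9)C3 | intermediate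
22 | gallocatechin-(4α→8)-epicatechin, (2R,3S,4S)-4-[(2R,3R)-2-(3,4-dihydroxyphenyl)-3,5,7-trihydroxychroman-8-yl]-2-(3,4,5-trihydroxyphenyl)chromane-3,5,7-triol | Oc1cc(O)c2c(c1)O[C@H](c1cc(O)c(O)c(O)c1)[C@@H](O)[C@@H]2c1c(O)cc(O)c2c1O[C@H](c1ccc(O)c(O)c1)[C@H](O)C2 | target

**Step count**

Total: 12 steps. Longest linear sequence: 9 steps (steps 1, 2, 3, 4, 6, 7, 10, 11, 12, from (−)-epicatechin).

**Steps most likely to fail**

Step 10. Migration of the doubly ortho-substituted ring A onto a carbene carbon that already carries the doubly ortho-substituted ring D may be slow. The vinyl diazo compound could then cyclise to a pyrazole before it meets palladium, the allyl complex could be held up by reversible sulfinate capture, and ligand control at C2 could be eroded by the crowded environment. The fallback sets out from 12 and 17 and returns at 19. Iodophenol 17 is converted with n-BuLi (2 equiv, THF, −78 °C) into its C,O-dilithio derivative, which adds to the carbonyl group of enone 12 to give the triaryl allylic alcohol F1 (either carbinol epimer serves). A BINOL-derived chiral N-triflylphosphoramide then ionises it to the 1,1,3-triarylallyl cation paired with the chiral anion, and the ortho phenol closes ring C at C2 in an enantioselective Brønsted acid catalysed allylic substitution, giving 19.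

Step 7. Condensation at the twisted, doubly ortho-substituted ketone may be slower than aza-Michael addition of the hydrazide to the enone followed by ring closure to a pyrazoline. The fallback sets out from 4 and 10 and returns at 14. Aldehyde 10 is homologated by Horner–Wadsworth–Emmons reaction with diethyl cyanomethylphosphonate (NaH, THF) to the (E)-cinnamonitrile F2. Aryllithium 6, made from 4 as in step 4, adds to the nitrile carbon, and a methanol quench gives the N–H ketimine F3. This exchanges with 13 (AcOH, MeOH/THF, rt) with loss of ammonia to give 14; transimination of an N–H imine requires no attack on a hindered carbonyl group.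

Step 11. Borane addition to the crowded trisubstituted alkene may be sluggish, and approach from the ring B face may compete, so that facial selectivity is incomplete. The fallback sets out from 19 and returns at 21. OsO4 (cat.) with N-methylmorpholine N-oxide dihydroxylates the alkene on the face opposite ring B to the 3,4-cis-diol F4. Et3SiH with CF3CO2H in CH2Cl2 at low temperature then removes the tertiary, doubly benzylic C4 hydroxyl through the C4 cation. Hydride should enter axially on the face opposite ring B, as in known ionic reductions of 4-aryl-flavan-4-ols, so that ring D ends equatorial, cis to ring B and trans to O3, which is 21.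

**Further compounds**

F1 | step 10 | (E)-1-[2-hydroxy-4,6-bis(benzyloxy)phenyl]-1-[(2R,3R)-penta-O-benzylepicatechin-8-yl]-3-[3,4,5-tris(benzyloxy)phenyl]prop-2-en-1-ol (carbinol centre unassigned) | Oc1cc(OCc9ccccc9)cc(OCc9ccccc9)c1C(O)(/C=C/c1cc(OCc9ccccc9)c(OCc9ccccc9)c(OCc9ccccc9)c1)c1c(OCc9ccccc9)cc(OCc9ccccc9)c3c1O[C@H](c1ccc(OCc9ccccc9)c(OCc9ccccc9)c1)[C@H](OCc9ccccc9)C3
F2 | step 7 | (E)-3-[3,4,5-tris(benzyloxy)phenyl]prop-2-enenitrile | N#C/C=C/c1cc(OCc9ccccc9)c(OCc9ccccc9)c(OCc9ccccc9)c1
F3 | step 7 | N–H ketimine, (E)-1-[(2R,3R)-penta-O-benzylepicatechin-8-yl]-3-[3,4,5-tris(benzyloxy)phenyl]prop-2-en-1-imine | O(Cc9ccccc9)c1cc(OCc9ccccc9)c2c(c1C(=N)/C=C/c1cc(OCc9ccccc9)c(OCc9ccccc9)c(OCc9ccccc9)c1)O[C@H](c1ccc(OCc9ccccc9)c(OCc9ccccc9)c1)[C@H](OCc9ccccc9)C2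
F4 | step 11 | 3,4-cis-diol of 19, both hydroxyls on the face opposite ring B, ring D at C4 cis to ring B (lower unit 2R,3R) | O(Cc9ccccc9)c1cc(OCc9ccccc9)c2c(c1)O[C@H](c1cc(OCc9ccccc9)c(OCc9ccccc9)c(OCc9ccccc9)c1)[C@@H](O)[C@]2(O)c1c(OCc9ccccc9)cc(OCc9ccccc9)c3c1O[C@H](c1ccc(OCc9ccccc9)c(OCc9ccccc9)c1)[C@H](OCc9ccccc9)C3
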